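**Retrosynthetic overview**

1. The side chain comes last. The C1 tert-butyl acetate arm of methylidene-hydroazulene 23 is joined to a (5S)-menthyloxybutenolide by enolate Michael addition, so the lactone ring arrives preformed. The ester is then taken to CH2OAc, and C8=CH2 comes from the C8 ketone.
2. Hydroazulenone 22 comes from the oxygen-bridged tricycle 17 by enone hydrogenation, SmI2 cleavage of the C8a–O bond (which sets C8a–H) and Barton–McCombie removal of the C5 oxygen.
3. Key disconnection: intramolecular 3-oxidopyrylium–alkene (5+2) cycloaddition of acetoxypyranone 12. It forms C8a–C3a and C5–C4 and closes the five- and seven-membered carbocycles together, with the oxygen bridge as a third, temporary ring. The feature it rests on: in the seven-membered ring the only trigonal carbon, C8 (=CH2), is next to ring-fusion C8a, and the CMe2 carbon C4 lies beyond the other ring-fusion carbon C3a. This is the C3 / C2 / alkene-terminus pattern of an oxidopyrylium adduct whose C2 carries a quaternary carbon tethered to a prenyl unit.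
4. So that the quaternary carbon steers the cycloaddition the right way, the acetate arm is carried through it as a slim ethynyl group and grown to CH2CO2t-Bu afterwards.
5. Pyranone 12 comes from furyl carbinol 10 (Achmatowicz), which comes from α-quaternary aldehyde 6, which comes from the Sharpless epoxide of geraniol opened at C3 by an alkynylalane.

Key step: step 7

Remark: azulene numbering is used for the carbocyclic core (C1 quaternary carbon, C3a and C8a ring fusion, C4 gem-dimethyl, C8 methylidene). The carbinol carbon of 10 and C2/C6 of 11 and 12 are formed as epimer mixtures; all of them become trigonal in 13, so their SMILES leave these centres open.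

**Route**

Step 1
Reactants: 1 geraniol
Product: 2 [(2S,3S)-3-methyl-3-(4-methylpent-3-en-1-yl)oxiran-2-yl]methanol
Conditions: Ti(OiPr)4 (5 mol%), L-(+)-diethyl tartrate (6 mol%), t-BuOOH, 4 Å MS, CH2Cl2, −20 °C
Reagents that add atoms: tert-butyl hydroperoxide, CC(C)(C)OO
Why: Sharpless asymmetric epoxidation of the allylic alcohol; the L-(+)-tartrate complex should deliver oxygen to the alkene face that gives the (2S,3S)-epoxide, which fixes the configuration of the future quaternary carbon, while the remote trisubstituted alkene is not touched.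

Step 2
Reactants: 2 [(2S,3S)-3-methyl-3-(4-methylpent-3-en-1-yl)oxiran-2-yl]methanol; 3 ethynyltrimethylsilane
Product: 5 (2R,3S)-3-methyl-3-(4-methylpent-3-en-1-yl)-5-(trimethylsilyl)pent-4-yne-1,2-diol, via alkynylalane 4 (not isolated)
Conditions: 3, n-BuLi, toluene, 0 °C; Et2AlCl; then 2, 0 → 25 °C; aq. Rochelle salt
Reagents that add atoms: none
Why: Regioselective opening of a 2,3-epoxy alcohol by an alkynylalane (Nozaki–Oshima type); the aluminium-activated epoxide should be attacked at the tertiary C3 with inversion, which creates the all-carbon quaternary centre (3S).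

Step 3
Reactants: 5 (2R,3S)-3-methyl-3-(4-methylpent-3-en-1-yl)-5-(trimethylsilyl)pent-4-yne-1,2-diol
Product: 6 (2S)-2,6-dimethyl-2-[(trimethylsilyl)ethynyl]hept-5-enal
Conditions: NaIO4, THF/H2O, 0 → 25 °C
Reagents that add atoms: none
Why: Periodate glycol cleavage (Malaprade) removes C1 as formaldehyde and leaves an α-quaternary aldehyde that cannot enolise and therefore keeps its configuration.

Step 4
Reactants: 6 (2S)-2,6-dimethyl-2-[(trimethylsilyl)ethynyl]hept-5-enal; 7 furan
Product: 10 (2S)-2-ethynyl-1-(furan-2-yl)-2,6-dimethylhept-5-en-1-ol (C1 epimers), via 2-furyllithium 8 (not isolated), via silylated lithium alkoxide 9 (not isolated)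
Conditions: furan, n-BuLi, THF, 0 °C; then 6, −78 °C; then MeOH, K2CO3, 25 °C
Reagents that add atoms: none
Why: 1,2-Addition of an aryllithium to a non-enolisable aldehyde, followed by base-mediated methanolysis of the alkynyl–silicon bond; the new carbinol centre forms as an epimer mixture that is erased in step 7.

Step 5
Reactants: 10 (2S)-2-ethynyl-1-(furan-2-yl)-2,6-dimethylhept-5-en-1-ol
Product: 11 2-[(3S)-3,7-dimethyloct-6-en-1-yn-3-yl]-6-hydroxy-2H-pyran-3(6H)-one (C2/C6 isomers)
Conditions: VO(acac)2 (5 mol%), t-BuOOH, CH2Cl2, 0 → 25 °C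
Reagents that add atoms: tert-butyl hydroperoxide, CC(C)(C)OO
Why: Achmatowicz rearrangement; the hydroxyl-directed vanadium-catalysed oxidation should act on the furan only, since the trisubstituted alkene is too remote from the hydroxyl for directed epoxidation and the alkyne is inert.

Step 6
Reactants: 11 2-[(3S)-3,7-dimethyloct-6-en-1-yn-3-yl]-6-hydroxy-2H-pyran-3(6H)-one
Product: 12 6-[(3S)-3,7-dimethyloct-6-en-1-yn-3-yl]-5-oxo-5,6-dihydro-2H-pyran-2-yl acetate (C2/C6 isomers)
Conditions: Ac2O, pyridine, DMAP (cat.), CH2Cl2, 0 °C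
Reagents that add atoms: acetic anhydride, CC(=O)OC(C)=O
Why: Acetylation of the anomeric hydroxyl installs the leaving group for pyrylium formation; the weak base and low temperature should avoid premature elimination.

Step 7
Reactants: 12 6-[(3S)-3,7-dimethyloct-6-en-1-yn-3-yl]-5-oxo-5,6-dihydro-2H-pyran-2-yl acetate
Product: 14 (1S,3aS,5S,8aR)-1-ethynyl-1,4,4-trimethyl-2,3,3a,4-tetrahydro-1H-5,8a-epoxyazulen-8(5H)-one, via 3-oxidopyrylium 13 (not isolated)
Conditions: DBU (1.5 equiv), MeCN (0.005–0.01 M), 25 → 80 °C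
Reagents that add atoms: none
Why: DBU removes the acidic C2 proton of the pyranone and acetate leaves from C6, giving the aromatic 3-oxidopyrylium 13, whose five-atom, four-electron unit adds suprafacially to the tethered alkene in a concerted (5+2) cycloaddition; the closest known reaction type is the intramolecular oxidopyrylium–alkene cycloaddition of Achmatowicz-derived acetoxypyranones (Sammes–Wender type). The five-membered ring closes by bonding of pyrylium C2 to the inner alkene carbon through the three-atom tether, which can only span the ring-oxygen side of the dipole, so the tether is exo and the new C3a hydrogen is endo; the seven-membered ring closes in the same event by bonding of C6 to the CMe2 carbon and is bridged by the ring oxygen, which fixes C5 and C8a relative to C3a. Which face of the pyrylium is attacked is decided by the quaternary carbon: with the tether held on the oxygen side, one of its two other substituents must nearly eclipse the C2–C3 bond next to the oxido oxygen and the other points away from the dipole, and the rod-like ethynyl group (A value about 0.4) should take the eclipsed site in preference to methyl (about 1.7). That arrangement is the one in which the C3a hydrogen ends up cis to the ethynyl arm, as the target requires. The step needs this facial selectivity and trapping that is faster than pyrylium dimerisation; the first rests on the ethynyl-versus-methyl difference, the second on high dilution and on heat, which returns dimer to monomer.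

Step 8
Reactants: 14 (1S,3aS,5S,8aR)-1-ethynyl-1,4,4-trimethyl-2,3,3a,4-tetrahydro-1H-5,8a-epoxyazulen-8(5H)-one
Product: 15 [(1S,3aS,5S,8aR)-1,4,4-trimethyl-8-oxo-2,3,3a,4,5,8-hexahydro-1H-5,8a-epoxyazulen-1-yl]acetaldehyde
Conditions: [CpRu(MeCN){2-Ph2P-6-(t-Bu)C5H3N}2]PF6 (5 mol%), acetone/H2O, 70 °C
Reagents that add atoms: water, O
Why: Ruthenium-catalysed anti-Markovnikov hydration of a terminal alkyne through a vinylidene complex should give the aldehyde under neutral conditions that leave the enone and the bridging ether intact.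

Step 9
Reactants: 15 [(1S,3aS,5S,8aR)-1,4,4-trimethyl-8-oxo-2,3,3a,4,5,8-hexahydro-1H-5,8a-epoxyazulen-1-yl]acetaldehyde
Product: 16 [(1S,3aS,5S,8aR)-1,4,4-trimethyl-8-oxo-2,3,3a,4,5,8-hexahydro-1H-5,8a-epoxyazulen-1-yl]acetic acid
Conditions: NaClO2, NaH2PO4, 2-methylbut-2-ene, t-BuOH/H2O, 0 → 25 °C
Reagents that add atoms: sodium chlorite, [Na+].[O-]Cl=O
Why: Pinnick oxidation converts the aldehyde to the acid without touching the enone; the alkene scavenger removes hypochlorous acid.

Step 10
Reactants: 16 [(1S,3aS,5S,8aR)-1,4,4-trimethyl-8-oxo-2,3,3a,4,5,8-hexahydro-1H-5,8a-epoxyazulen-1-yl]acetic acid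
Product: 17 tert-butyl [(1S,3aS,5S,8aR)-1,4,4-trimethyl-8-oxo-2,3,3a,4,5,8-hexahydro-1H-5,8a-epoxyazulen-1-yl]acetate
Conditions: O-tert-butyl-N,N'-diisopropylisourea, CH2Cl2, 25 °C
Reagents that add atoms: O-tert-butyl-N,N'-diisopropylisourea, CC(C)NC(=NC(C)C)OC(C)(C)C
Why: Esterification by tert-butyl transfer from the protonated isourea proceeds under neutral conditions and gives an ester that later resists alkoxide, borohydride and hydroxide.

Step 11
Reactants: 17 tert-butyl [(1S,3aS,5S,8aR)-1,4,4-trimethyl-8-oxo-2,3,3a,4,5,8-hexahydro-1H-5,8a-epoxyazulen-1-yl]acetate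
Product: 18 tert-butyl [(1S,3aS,5S,8aR)-1,4,4-trimethyl-8-oxooctahydro-1H-5,8a-epoxyazulen-1-yl]acetate
Conditions: H2 (1 atm), 10% Pd/C, EtOAc, 25 °C
Reagents that add atoms: none
Why: Catalytic hydrogenation of the strained enone alkene; no stereocentre is formed, and removing the alkene first makes the later SmI2 cleavage unambiguous.

Step 12
Reactants: 18 tert-butyl [(1S,3aS,5S,8aR)-1,4,4-trimethyl-8-oxooctahydro-1H-5,8a-epoxyazulen-1-yl]acetate
Product: 20 tert-butyl [(1S,3aR,5S,8aR)-5-hydroxy-1,4,4-trimethyl-8-oxodecahydroazulen-1-yl]acetate, via samarium enolate 19 (not isolated)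
Conditions: SmI2 (2.5 equiv), t-BuOH, THF, −78 °C
Reagents that add atoms: none
Why: SmI2 reductive cleavage of an α-alkoxy ketone breaks the C8a–O bond and gives a samarium enolate and the C5 alkoxide; kinetic C-protonation by the bulky alcohol on the convex face, away from the C4 carbon of the seven-membered ring, should place the C8a hydrogen cis to the C3a hydrogen.

Step 13
Reactants: 20 tert-butyl [(1S,3aR,5S,8aR)-5-hydroxy-1,4,4-trimethyl-8-oxodecahydroazulen-1-yl]acetate
Product: 21 tert-butyl [(1S,3aR,5S,8aR)-5-(imidazol-1-ylcarbonothioyloxy)-1,4,4-trimethyl-8-oxodecahydroazulen-1-yl]acetate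
Conditions: 1,1'-thiocarbonyldiimidazole, DMAP, ClCH2CH2Cl, 80 °C
Reagents that add atoms: 1,1'-thiocarbonyldiimidazole, S=C(n1ccnc1)n1ccnc1
Why: Thioacylation of the secondary alcohol under non-enolising conditions prepares the Barton–McCombie substrate without disturbing the epimerisable C8a centre.

Step 14
Reactants: 21 tert-butyl [(1S,3aR,5S,8aR)-5-(imidazol-1-ylcarbonothioyloxy)-1,4,4-trimethyl-8-oxodecahydroazulen-1-yl]acetate
Product: 22 tert-butyl [(1S,3aR,8aR)-1,4,4-trimethyl-8-oxodecahydroazulen-1-yl]acetate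
Conditions: Bu3SnH, AIBN (cat.), toluene, 110 °C
Reagents that add atoms: none
Why: Barton–McCombie deoxygenation: the tin radical adds to sulfur, the secondary C5 radical is released and is reduced by the stannane; no stereocentre remains at C5.

Step 15
Reactants: 22 tert-butyl [(1S,3aR,8aR)-1,4,4-trimethyl-8-oxodecahydroazulen-1-yl]acetate
Product: 23 tert-butyl [(1S,3aR,8aS)-1,4,4-trimethyl-8-methylidenedecahydroazulen-1-yl]acetate
Conditions: Cp2TiMe2 (2 equiv), toluene, 65 °C, dark
Reagents that add atoms: dimethyltitanocene, C[Ti](C)(C1C=CC=C1)C1C=CC=C1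
Why: Petasis methylenation is non-basic, so the C8a centre next to the ketone is not epimerised, and the ketone should react well before the hindered tert-butyl ester.

Step 16
Reactants: 24 5-hydroxyfuran-2(5H)-one; 25 (1S,2R,5S)-(+)-menthol
Product: 26 (5S)-5-{[(1S,2R,5S)-5-methyl-2-(propan-2-yl)cyclohexyl]oxy}furan-2(5H)-one
Conditions: TsOH·H2O (cat.), toluene, reflux (Dean–Stark); crystallisation from petroleum ether
Reagents that add atoms: none
Why: Acid-catalysed acetalisation; the C5 epimers interconvert under acid and the (5S) isomer is collected by crystallisation, as in the known preparation of its enantiomer from (−)-menthol.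

Step 17
Reactants: 23 tert-butyl [(1S,3aR,8aS)-1,4,4-trimethyl-8-methylidenedecahydroazulen-1-yl]acetate; 26 (5S)-5-{[(1S,2R,5S)-5-methyl-2-(propan-2-yl)cyclohexyl]oxy}furan-2(5H)-one
Product: 28 tert-butyl (2R)-2-[(2S,3R)-2-{[(1S,2R,5S)-5-methyl-2-(propan-2-yl)cyclohexyl]oxy}-5-oxooxolan-3-yl]-2-[(1R,3aR,8aS)-1,4,4-trimethyl-8-methylidenedecahydroazulen-1-yl]acetate, via lithium enolate 27 (not isolated)
Conditions: LDA, THF, −78 → −40 °C; then 26, −78 °C; aq. NH4Cl
Reagents that add atoms: none
Why: Michael addition of a lithium ester enolate to a γ-alkoxybutenolide: the menthyloxy group forces attack on the opposite ring face and so sets the lactone carbon (R), while the side-chain carbon is set by the mutual approach of the two π systems, expected through a synclinal (Seebach-type) arrangement that keeps the enolate oxygens over the lactone carbonyl and turns the bulky hydroazulenyl group away from C5, which corresponds to (R).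

Step 18
Reactants: 28 the Michael adduct of step 17
Product: 30 tert-butyl (2R)-2-[(3R)-5-oxooxolan-3-yl]-2-[(1R,3aR,8aS)-1,4,4-trimethyl-8-methylidenedecahydroazulen-1-yl]acetate, via hydroxy acid 29 (not isolated)
Conditions: NaBH4, KOH, EtOH/H2O, 0 → 25 °C; then 1 M HCl to pH 2, 0 °C
Reagents that add atoms: none
Why: Hydroxide opens the lactone acetal to the aldehyde carboxylate with loss of menthol, borohydride reduces the aldehyde at once, and acidification closes the γ-lactone; the tert-butyl ester survives and the lactone carbon is reduced before it can epimerise.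

Step 19
Reactants: 30 tert-butyl (2R)-2-[(3R)-5-oxooxolan-3-yl]-2-[(1R,3aR,8aS)-1,4,4-trimethyl-8-methylidenedecahydroazulen-1-yl]acetate
Product: 32 (2R)-2-[(3R)-5-oxooxolan-3-yl]-2-[(1R,3aR,8aS)-1,4,4-trimethyl-8-methylidenedecahydroazulen-1-yl]acetic acid, via trimethylsilyl ester 31 (not isolated)
Conditions: TMSOTf, 2,6-lutidine, CH2Cl2, 0 °C; then H2O
Reagents that add atoms: none
Why: Silyl triflate–mediated cleavage of the tert-butyl ester (loss of isobutene) under buffered, aprotic conditions avoids the protic acid that would isomerise the exocyclic alkene.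

Step 20
Reactants: 32 (2R)-2-[(3R)-5-oxooxolan-3-yl]-2-[(1R,3aR,8aS)-1,4,4-trimethyl-8-methylidenedecahydroazulen-1-yl]acetic acid
Product: 34 (4R)-4-{(1R)-2-hydroxy-1-[(1R,3aR,8aS)-1,4,4-trimethyl-8-methylidenedecahydroazulen-1-yl]ethyl}oxolan-2-one, via acyl imidazolide 33 (not isolated)
Conditions: CDI, THF, 25 °C; then NaBH4, H2O, 0 °C
Reagents that add atoms: none
Why: Reduction of the activated acyl imidazolide by borohydride is much faster than reduction of the γ-lactone and, unlike borane, does not touch the 1,1-disubstituted alkene.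

Step 21
Reactants: 34 (4R)-4-{(1R)-2-hydroxy-1-[(1R,3aR,8aS)-1,4,4-trimethyl-8-methylidenedecahydroazulen-1-yl]ethyl}oxolan-2-one
Product: 35 (2R)-2-[(3R)-5-oxooxolan-3-yl]-2-[(1R,3aR,8aS)-1,4,4-trimethyl-8-methylidenedecahydroazulen-1-yl]ethyl acetate (target)
Conditions: Ac2O, pyridine, DMAP (cat.), CH2Cl2, 0 °C
Reagents that add atoms: acetic anhydride, CC(=O)OC(C)=O
Why: Acetylation of the primary alcohol completes the target; no stereocentre is affected.

**Compound list**

1 | geraniol, (2E)-3,7-dimethylocta-2,6-dien-1-ol | CC(C)=CCC/C(C)=C/CO | starting material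
2 | [(2S,3S)-3-methyl-3-(4-methylpent-3-en-1-yl)oxiran-2-yl]methanol | CC(C)=CCC[C@]1(C)O[C@H]1CO | intermediate
3 | ethynyltrimethylsilane | C#C[Si](C)(C)C | starting material
4 | diethyl[(trimethylsilyl)ethynyl]alane | CC[Al](CC)C#C[Si](C)(C)C | intermediate (not isolated)
5 | (2R,3S)-3-methyl-3-(4-methylpent-3-en-1-yl)-5-(trimethylsilyl)pent-4-yne-1,2-diol | CC(C)=CCC[C@@](C)(C#C[Si](C)(C)C)[C@@H](O)CO | intermediate
6 | (2S)-2,6-dimethyl-2-[(trimethylsilyl)ethynyl]hept-5-enal | CC(C)=CCC[C@@](C)(C#C[Si](C)(C)C)C=O | intermediate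
7 | furan | c1ccoc1 | starting material
8 | 2-furyllithium | [Li]c1ccco1 | intermediate (not isolated)
9 | lithium (2S)-1-(furan-2-yl)-2,6-dimethyl-2-[(trimethylsilyl)ethynyl]hept-5-en-1-olate (C1 epimers) | CC(C)=CCC[C@@](C)(C#C[Si](C)(C)C)C(O[Li])c1ccco1 | intermediate (not isolated)
10 | (2S)-2-ethynyl-1-(furan-2-yl)-2,6-dimethylhept-5-en-1-ol (C1 epimers) | CC(C)=CCC[C@@](C)(C#C)C(O)c1ccco1 | intermediate
11 | 2-[(3S)-3,7-dimethyloct-6-en-1-yn-3-yl]-6-hydroxy-2H-pyran-3(6H)-one (C2/C6 isomers) | CC(C)=CCC[C@@](C)(C#C)C1OC(O)C=CC1=O | intermediate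
12 | 6-[(3S)-3,7-dimethyloct-6-en-1-yn-3-yl]-5-oxo-5,6-dihydro-2H-pyran-2-yl acetate (C2/C6 isomers) | CC(C)=CCC[C@@](C)(C#C)C1OC(OC(C)=O)C=CC1=O | intermediate (key-step precursor)
13 | 2-[(3S)-3,7-dimethyloct-6-en-1-yn-3-yl]pyrylium-3-olate | CC(C)=CCC[C@@](C)(C#C)c1[o+]cccc1[O-] | intermediate (not isolated)
14 | (1S,3aS,5S,8aR)-1-ethynyl-1,4,4-trimethyl-2,3,3a,4-tetrahydro-1H-5,8a-epoxyazulen-8(5H)-one | O=C1C=C[C@H]2C(C)(C)[C@@H]3CC[C@@](C)(C#C)[C@@]13O2 | intermediate (key-step product)
15 | [(1S,3aS,5S,8aR)-1,4,4-trimethyl-8-oxo-2,3,3a,4,5,8-hexahydro-1H-5,8a-epoxyazulen-1-yl]acetaldehyde | O=C1C=C[C@H]2C(C)(C)[C@@H]3CC[C@@](C)(CC=O)[C@@]13O2 | intermediate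
16 | [(1S,3aS,5S,8aR)-1,4,4-trimethyl-8-oxo-2,3,3a,4,5,8-hexahydro-1H-5,8a-epoxyazulen-1-yl]acetic acid | O=C1C=C[C@H]2C(C)(C)[C@@H]3CC[C@@](C)(CC(=O)O)[C@@]13O2 | intermediate
17 | tert-butyl [(1S,3aS,5S,8aR)-1,4,4-trimethyl-8-oxo-2,3,3a,4,5,8-hexahydro-1H-5,8a-epoxyazulen-1-yl]acetate | O=C1C=C[C@H]2C(C)(C)[C@@H]3CC[C@@](C)(CC(=O)OC(C)(C)C)[C@@]13O2 | intermediate
18 | tert-butyl [(1S,3aS,5S,8aR)-1,4,4-trimethyl-8-oxooctahydro-1H-5,8a-epoxyazulen-1-yl]acetate | O=C1CC[C@H]2C(C)(C)[C@@H]3CC[C@@](C)(CC(=O)OC(C)(C)C)[C@@]13O2 | intermediate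
19 | samarium enolate / C5 samarium alkoxide of 20 | I[Sm](I)OC1=C2[C@](C)(CC(=O)OC(C)(C)C)CC[C@H]2C(C)(C)[C@@H](O[Sm](I)I)CC1 | intermediate (not isolated)
20 | tert-butyl [(1S,3aR,5S,8aR)-5-hydroxy-1,4,4-trimethyl-8-oxodecahydroazulen-1-yl]acetate | O=C1CC[C@H](O)C(C)(C)[C@@H]2CC[C@@](C)(CC(=O)OC(C)(C)C)[C@H]12 | intermediate
21 | tert-butyl [(1S,3aR,5S,8aR)-5-(imidazol-1-ylcarbonothioyloxy)-1,4,4-trimethyl-8-oxodecahydroazulen-1-yl]acetate | O=C1CC[C@H](OC(=S)n3ccnc3)C(C)(C)[C@@H]2CC[C@@](C)(CC(=O)OC(C)(C)C)[C@H]12 | intermediate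
22 | tert-butyl [(1S,3aR,8aR)-1,4,4-trimethyl-8-oxodecahydroazulen-1-yl]acetate | O=C1CCCC(C)(C)[C@@H]2CC[C@@](C)(CC(=O)OC(C)(C)C)[C@H]12 | intermediate
23 | tert-butyl [(1S,3aR,8aS)-1,4,4-trimethyl-8-methylidenedecahydroazulen-1-yl]acetate | C=C1CCCC(C)(C)[C@@H]2CC[C@@](C)(CC(=O)OC(C)(C)C)[C@H]12 | intermediate
24 | 5-hydroxyfuran-2(5H)-one | OC1OC(=O)C=C1 | starting material
25 | (1S,2R,5S)-(+)-menthol | C[C@H]1CC[C@@H]([C@H](C1)O)C(C)C | starting material
26 | (5S)-5-{[(1S,2R,5S)-5-methyl-2-(propan-2-yl)cyclohexyl]oxy}furan-2(5H)-one | O=C1C=C[C@@H](O[C@H]2C[C@@H](C)CC[C@@H]2C(C)C)O1 | intermediate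
27 | lithium E(O)-enolate of 23 | C=C1CCCC(C)(C)[C@@H]2CC[C@@](C)(/C=C(/O[Li])OC(C)(C)C)[C@H]12 | intermediate (not isolated)
28 | tert-butyl (2R)-2-[(2S,3R)-2-{[(1S,2R,5S)-5-methyl-2-(propan-2-yl)cyclohexyl]oxy}-5-oxooxolan-3-yl]-2-[(1R,3aR,8aS)-1,4,4-trimethyl-8-methylidenedecahydroazulen-1-yl]acetate | C=C1CCCC(C)(C)[C@@H]2CC[C@@](C)([C@H](C(=O)OC(C)(C)C)[C@@H]3[C@@H](O[C@H]4C[C@@H](C)CC[C@@H]4C(C)C)OC(=O)C3)[C@H]12 | intermediate
29 | (3R,4R)-5-tert-butoxy-3-(hydroxymethyl)-5-oxo-4-[(1R,3aR,8aS)-1,4,4-trimethyl-8-methylidenedecahydroazulen-1-yl]pentanoic acid | C=C1CCCC(C)(C)[C@@H]2CC[C@@](C)([C@H](C(=O)OC(C)(C)C)[C@H](CO)CC(=O)O)[C@H]12 | intermediate (not isolated)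
30 | tert-butyl (2R)-2-[(3R)-5-oxooxolan-3-yl]-2-[(1R,3aR,8aS)-1,4,4-trimethyl-8-methylidenedecahydroazulen-1-yl]acetate | C=C1CCCC(C)(C)[C@@H]2CC[C@@](C)([C@H](C(=O)OC(C)(C)C)[C@@H]3COC(=O)C3)[C@H]12 | intermediate
31 | trimethylsilyl ester of 32 | C=C1CCCC(C)(C)[C@@H]2CC[C@@](C)([C@H](C(=O)O[Si](C)(C)C)[C@@H]3COC(=O)C3)[C@H]12 | intermediate (not isolated)
32 | (2R)-2-[(3R)-5-oxooxolan-3-yl]-2-[(1R,3aR,8aS)-1,4,4-trimethyl-8-methylidenedecahydroazulen-1-yl]acetic acid | C=C1CCCC(C)(C)[C@@H]2CC[C@@](C)([C@H](C(=O)O)[C@@H]3COC(=O)C3)[C@H]12 | intermediate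
33 | acyl imidazolide of 32 | C=C1CCCC(C)(C)[C@@H]2CC[C@@](C)([C@H](C(=O)n4ccnc4)[C@@H]3COC(=O)C3)[C@H]12 | intermediate (not isolated)
34 | (4R)-4-{(1R)-2-hydroxy-1-[(1R,3aR,8aS)-1,4,4-trimethyl-8-methylidenedecahydroazulen-1-yl]ethyl}oxolan-2-one | C=C1CCCC(C)(C)[C@@H]2CC[C@@](C)([C@H](CO)[C@@H]3COC(=O)C3)[C@H]12 | intermediate
35 | (2R)-2-[(3R)-5-oxooxolan-3-yl]-2-[(1R,3aR,8aS)-1,4,4-trimethyl-8-methylidenedecahydroazulen-1-yl]ethyl acetate | C=C1CCCC(C)(C)[C@@H]2CC[C@@](C)([C@H](COC(C)=O)[C@@H]3COC(=O)C3)[C@H]12 | target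

**Step count**

Total: 21 steps. Longest linear sequence: 20 steps (1 to 35 through steps 1–15 and 17–21); step 16 is a one-step side branch.

**Steps most likely to fail**

Step 7. The pyrylium may dimerise or decay faster than the hindered trisubstituted alkene traps it, and the face selection exerted by the quaternary carbon may be low or may run opposite to the model. The fallback inverts the steric ranking at the quaternary carbon instead of changing conditions. It sets out from carbinol 10: double deprotonation (n-BuLi, 2 equiv, THF, −78 °C) and C-silylation with i-Pr3SiOTf should give the triisopropylsilyl-capped alkyne F1, whose rod now ends in a group far larger than methyl. Oxidation with VO(acac)2/t-BuOOH gives pyranone F2, acetylation gives acetate F3, and the same DBU-mediated cycloaddition gives the silylated adduct F4. If the parent ethynyl compound has given the C1-epimeric series, the reversed size order should place the arm on the required side here. Bu4NF in THF removes the silyl group and returns to 14.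

Step 17. The acceptor face is fixed by the menthyloxy group but the enolate face is not, so the side-chain carbon may form as the wrong epimer or as a mixture; the butenolide may also quench the hindered enolate by proton transfer. Switching to the Z(O)-enolate (LDA, THF–DMPU) is the first variable to try. The fallback uses an acyclic chiral-pool acceptor that can reach a closed, lithium-bridged transition state. From 23, the lithium enolate is added to ethyl (2E)-3-[(4S)-2,2-dimethyl-1,3-dioxolan-4-yl]prop-2-enoate at −78 °C; attack anti to the dioxolane oxygen through the eight-membered chelate open to an s-cis enoate is expected to give the syn adduct F5. H5IO6 in EtOAc cleaves the acetonide and the diol in one operation to aldehyde F6. NaBH4 in EtOH at 0 °C then reduces the aldehyde, and ring closure onto the ethyl ester (cat. PPTS) returns to lactone 30.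

Step 12. Protonation of the samarium enolate on the concave face, or on oxygen followed by unselective ketonisation, would give the trans-fused ketone. The fallback cleaves the bridge while the C1 arm is still the slim ethynyl group, so that the convex face is as open as it can be. From 14, conjugate reduction of the enone with [(Ph3P)CuH]6 (benzene, H2O, 25 °C), which leaves the alkyne alone, gives ketone F7. SmI2/t-BuOH at −78 °C gives hydroxy ketone F8, the ruthenium-catalysed hydration of step 8 gives aldehyde F9, and Pinnick oxidation gives acid F10. Esterification with O-tert-butyl-N,N'-diisopropylisourea returns to 20.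

Further compounds

F1 | step 7 | (2S)-1-(furan-2-yl)-2,6-dimethyl-2-{[tri(propan-2-yl)silyl]ethynyl}hept-5-en-1-ol (C1 epimers) | CC(C)=CCC[C@@](C)(C#C[Si](C(C)C)(C(C)C)C(C)C)C(O)c1ccco1
F2 | step 7 | 6-hydroxy-2-[(3S)-3,7-dimethyl-1-[tri(propan-2-yl)silyl]oct-6-en-1-yn-3-yl]-2H-pyran-3(6H)-one (C2/C6 isomers) | CC(C)=CCC[C@@](C)(C#C[Si](C(C)C)(C(C)C)C(C)C)C1OC(O)C=CC1=O
F3 | step 7 | 6-[(3S)-3,7-dimethyl-1-[tri(propan-2-yl)silyl]oct-6-en-1-yn-3-yl]-5-oxo-5,6-dihydro-2H-pyran-2-yl acetate (C2/C6 isomers) | CC(C)=CCC[C@@](C)(C#C[Si](C(C)C)(C(C)C)C(C)C)C1OC(OC(C)=O)C=CC1=O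
F4 | step 7 | (1S,3aS,5S,8aR)-1,4,4-trimethyl-1-{[tri(propan-2-yl)silyl]ethynyl}-2,3,3a,4-tetrahydro-1H-5,8a-epoxyazulen-8(5H)-one | O=C1C=C[C@H]2C(C)(C)[C@@H]3CC[C@@](C)(C#C[Si](C(C)C)(C(C)C)C(C)C)[C@@]13O2
F5 | step 17 | 1-tert-butyl 5-ethyl (2R,3R)-3-[(4S)-2,2-dimethyl-1,3-dioxolan-4-yl]-2-[(1R,3aR,8aS)-1,4,4-trimethyl-8-methylidenedecahydroazulen-1-yl]pentanedioate | C=C1CCCC(C)(C)[C@@H]2CC[C@@](C)([C@H](C(=O)OC(C)(C)C)[C@@H](CC(=O)OCC)[C@H]3COC(C)(C)O3)[C@H]12
F6 | step 17 | 1-tert-butyl 5-ethyl (2R,3R)-3-formyl-2-[(1R,3aR,8aS)-1,4,4-trimethyl-8-methylidenedecahydroazulen-1-yl]pentanedioate | C=C1CCCC(C)(C)[C@@H]2CC[C@@](C)([C@H](C(=O)OC(C)(C)C)[C@@H](CC(=O)OCC)C=O)[C@H]12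
F7 | step 12 | (1S,3aS,5S,8aR)-1-ethynyl-1,4,4-trimethylhexahydro-1H-5,8a-epoxyazulen-8(5H)-one | O=C1CC[C@H]2C(C)(C)[C@@H]3CC[C@@](C)(C#C)[C@@]13O2
F8 | step 12 | (3R,3aR,6S,8aR)-3-ethynyl-6-hydroxy-3,7,7-trimethyloctahydroazulen-4(1H)-one | O=C1CC[C@H](O)C(C)(C)[C@@H]2CC[C@@](C)(C#C)[C@H]12
F9 | step 12 | [(1S,3aR,5S,8aR)-5-hydroxy-1,4,4-trimethyl-8-oxodecahydroazulen-1-yl]acetaldehyde | O=C1CC[C@H](O)C(C)(C)[C@@H]2CC[C@@](C)(CC=O)[C@H]12
F10 | step 12 | [(1S,3aR,5S,8aR)-5-hydroxy-1,4,4-trimethyl-8-oxodecahydroazulen-1-yl]acetic acid | O=C1CC[C@H](O)C(C)(C)[C@@H]2CC[C@@](C)(CC(=O)O)[C@H]12
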